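**Retrosynthetic overview**
1. Target 28 comes by global desilylation from the eight-membered (E)-1,3-dioxa-2-silacyclooct-5-ene 27, in which one tBu2Si unit bridges the secondary and the tertiary carbinol oxygens.
2. 27 comes from thiazole aldehyde 9, vinyl oxirane 22 and divalent silicon (tBu2Si from 25). The aldehyde carbon and the terminal vinyl CH2 are both electrophilic, and they can be joined because silylene insertion reverses the polarity of the vinyl oxirane.
3. Enabling feature: the array O–CH(secondary carbinol)–CH2–CH=CH(E)–C(tertiary carbinol)–O is an (E)-2-ene-1,5-diol. Its tertiary C–O carbon and the adjacent vinylic CH are the two ring carbons of a 2,2,3-trisubstituted vinyl oxirane.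
4. 22 comes from Sharpless epoxidation of (Z)-dienol 19, which comes from lactol Wittig opening of butenolide 16, made by B-alkyl Suzuki coupling (13 + 14). 9 comes from a Hantzsch thiazole (2 + 3), a Z-selective Wittig reaction and two ester-to-aldehyde reductions.
5. Ring order: thiazole (step 2); butenolide of 14 opened (step 9); oxirane (step 10); 1,2-oxasiletane, then dioxasilacyclooctene (both temporary, step 14); silacycle opened (step 15).

Key step: step 14

Assumption: the exchange of C–O for C–Si at the allylic oxirane carbon in step 14 is taken to proceed with retention of configuration. The Z geometry of 19 was chosen on that basis.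

**Fragment A (aldehyde 9)**

Step 1
Reactants: 1 ethyl 2-cyano-2-methylpropanoate
Product: 2 ethyl 3-amino-2,2-dimethyl-3-thioxopropanoate
Conditions: H2S, Et3N, pyridine, rt → 50 °C
Reagents that add atoms: hydrogen sulfide, S
Why: Base-catalysed thiolysis of a nitrile that the geminal ester activates should give the primary thioamide without touching the hindered ester.

Step 2
Reactants: 2 ethyl 3-amino-2,2-dimethyl-3-thioxopropanoate; 3 ethyl 4-chloroacetoacetate
Product: 4 ethyl 2-[4-(2-ethoxy-2-oxoethyl)-1,3-thiazol-2-yl]-2-methylpropanoate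
Conditions: EtOH, reflux; aq. NaHCO3 work-up
Reagents that add atoms: none
Why: In the Hantzsch thiazole synthesis, S-alkylation at CH2Cl followed by N-condensation with the ketone and dehydration places the acetate arm at C4 and the CMe2 ester at C2.

Step 3
Reactants: 4 ethyl 2-[4-(2-ethoxy-2-oxoethyl)-1,3-thiazol-2-yl]-2-methylpropanoate
Product: 5 ethyl 2-methyl-2-[4-(2-oxoethyl)-1,3-thiazol-2-yl]propanoate
Conditions: iBu2AlH (1.05 equiv), toluene, −78 °C; aq. potassium sodium tartrate
Reagents that add atoms: none
Why: This partial ester reduction should be chemoselective because hydride reaches the unhindered acetate-type ester far faster than the ester next to the quaternary carbon.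

Step 4
Reactants: 5 ethyl 2-methyl-2-[4-(2-oxoethyl)-1,3-thiazol-2-yl]propanoate; 6 but-3-en-1-yltriphenylphosphonium bromide
Product: 8 ethyl 2-{4-[(2Z)-hexa-2,5-dien-1-yl]-1,3-thiazol-2-yl}-2-methylpropanoate, via butenylidene ylide 7 (not isolated)
Conditions: 6, NaN(SiMe3)2, THF, 0 °C; then 5, −78 °C → rt
Reagents that add atoms: none
Why: A Wittig reaction of a non-stabilised ylide under lithium-free conditions proceeds through the kinetically favoured cis-oxaphosphetane and should give the Z alkene of the skipped diene.

Step 5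
Reactants: 8 ethyl 2-{4-[(2Z)-hexa-2,5-dien-1-yl]-1,3-thiazol-2-yl}-2-methylpropanoate
Product: 9 2-{4-[(2Z)-hexa-2,5-dien-1-yl]-1,3-thiazol-2-yl}-2-methylpropanal
Conditions: iBu2AlH (1.1 equiv), CH2Cl2, −78 °C; aq. potassium sodium tartrate
Reagents that add atoms: none
Why: In this partial ester reduction the aluminium hemiacetal of the neopentyl-type ester, also held by the thiazole nitrogen, should persist at −78 °C and release the non-enolisable aldehyde only on work-up.

**Fragment B (vinyl oxirane 22)**

Step 6
Reactants: 10 acryloyl chloride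
Product: 13 methyl N-ethenylcarbamate, via acryloyl azide 11 (not isolated), via vinyl isocyanate 12 (not isolated)
Conditions: NaN3, H2O/toluene, 0 °C; then MeOH, pyridine (cat.), hydroquinone (cat.), toluene, 85 °C
Reagents that add atoms: sodium azide, [Na+].[N-]=[N+]=[N-]; methanol, CO
Why: In the Curtius rearrangement the acyl azide loses nitrogen to give vinyl isocyanate, which methanol traps as the methyl carbamate.

Step 7
Reactants: 13 methyl N-ethenylcarbamate; 14 4-bromofuran-2(5H)-one
Product: 16 methyl N-[2-(5-oxo-2,5-dihydrofuran-3-yl)ethyl]carbamate, via B-alkyl-9-BBN 15 (not isolated)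
Conditions: 9-BBN-H, THF, 0 °C → rt; then 14, PdCl2(dppf) (5 mol %), AsPh3, aq. K3PO4, DMF/THF, rt
Reagents that add atoms: none
Why: Hydroboration places boron on the terminal carbon of the enecarbamate, and the B-alkyl Suzuki–Miyaura coupling then transfers the 2-(carbamoylamino)ethyl group to the activated vinylic bromide under a mild phosphate base.

Step 8
Reactants: 16 methyl N-[2-(5-oxo-2,5-dihydrofuran-3-yl)ethyl]carbamate
Product: 17 methyl N-[2-(5-hydroxy-2,5-dihydrofuran-3-yl)ethyl]carbamate (lactol epimers)
Conditions: iBu2AlH (2.2 equiv), CH2Cl2, −78 °C; aq. potassium sodium tartrate, used at once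
Reagents that add atoms: none
Why: In this 1,2-reduction of the butenolide to the lactol, the N-metallated carbamate resists hydride and a neutral work-up avoids dehydration to the furan.

Step 9
Reactants: 17 methyl N-[2-(5-hydroxy-2,5-dihydrofuran-3-yl)ethyl]carbamate
Product: 19 methyl N-[(3Z)-3-(hydroxymethyl)hexa-3,5-dien-1-yl]carbamate, via open hydroxy-enal 18 (not isolated)
Conditions: Ph3PCH3Br, KOtBu (3.5 equiv each), THF, 0 °C → rt
Reagents that add atoms: methyltriphenylphosphonium bromide, C[P+](c1ccccc1)(c1ccccc1)c1ccccc1.[Br-]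
Why: The Wittig methylenation acts on the open tautomer of the lactol, and because the ring held CHO cis to CH2OH, the trisubstituted alkene should emerge Z with vinyl cis to CH2OH.

Step 10
Reactants: 19 methyl N-[(3Z)-3-(hydroxymethyl)hexa-3,5-dien-1-yl]carbamate
Product: 20 methyl N-{2-[(2S,3R)-3-ethenyl-2-(hydroxymethyl)oxiran-2-yl]ethyl}carbamate
Conditions: Ti(OiPr)4 (20 mol %), L-(+)-diisopropyl tartrate (24 mol %), tBuOOH, 4 Å MS, CH2Cl2, −20 °C
Reagents that add atoms: tert-butyl hydroperoxide, CC(C)(C)OO
Why: In the Sharpless asymmetric epoxidation the allylic hydroxyl directs oxygen to the trisubstituted alkene only, the L-(+)-tartrate should select the face that gives the (2S,3R)-oxirane and so fixes the tertiary C–O stereocentre, and syn addition keeps vinyl cis to CH2OH.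

Step 11
Reactants: 20 methyl N-{2-[(2S,3R)-3-ethenyl-2-(hydroxymethyl)oxiran-2-yl]ethyl}carbamate
Product: 21 methyl N-{2-[(2S,3R)-2-(tert-butyldimethylsilyloxymethyl)-3-ethenyloxiran-2-yl]ethyl}carbamate
Conditions: TBSCl, imidazole, CH2Cl2, 0 °C → rt
Reagents that add atoms: tert-butyldimethylsilyl chloride, CC(C)(C)[Si](C)(C)Cl
Why: Standard O-silylation under weakly basic conditions removes the O–H bond without Payne migration or opening of the oxirane.

Step 12
Reactants: 21 methyl N-{2-[(2S,3R)-2-(tert-butyldimethylsilyloxymethyl)-3-ethenyloxiran-2-yl]ethyl}carbamate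
Product: 22 methyl N-(tert-butyldimethylsilyl)-N-{2-[(2S,3R)-2-(tert-butyldimethylsilyloxymethyl)-3-ethenyloxiran-2-yl]ethyl}carbamate
Conditions: KN(SiMe3)2, THF, −78 °C; TBSCl; pentane, filtration, used directly
Reagents that add atoms: tert-butyldimethylsilyl chloride, CC(C)(C)[Si](C)(C)Cl
Why: N-silylation of the potassium carbamate removes the last N–H bond that would quench a silylene, and the low temperature keeps the anion from attacking the oxirane.

**Silylene source**

Step 13
Reactants: 23 di-tert-butyldichlorosilane; 24 cyclohexene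
Product: 25 cis-7,7-di-tert-butyl-7-silabicyclo[4.1.0]heptane
Conditions: Li (excess), cyclohexene/THF, rt; distillation
Reagents that add atoms: none
Why: In this reductive silacyclopropanation lithium converts the dichlorosilane into a silylenoid that adds syn to cyclohexene, and the two tert-butyl groups make the strained ring isolable.

**Union and completion**

Step 14
Reactants: 22 methyl N-(tert-butyldimethylsilyl)-N-{2-[(2S,3R)-2-(tert-butyldimethylsilyloxymethyl)-3-ethenyloxiran-2-yl]ethyl}carbamate; 25 cis-7,7-di-tert-butyl-7-silabicyclo[4.1.0]heptane; 9 2-{4-[(2Z)-hexa-2,5-dien-1-yl]-1,3-thiazol-2-yl}-2-methylpropanal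
Product: 27 (4R,5E,8R)-2,2-di-tert-butyl-4-(tert-butyldimethylsilyloxymethyl)-4-{2-[(tert-butyldimethylsilyl)(methoxycarbonyl)amino]ethyl}-8-(2-{4-[(2Z)-hexa-2,5-dien-1-yl]-1,3-thiazol-2-yl}propan-2-yl)-1,3-dioxa-2-silacyclooct-5-ene, via vinyl-oxasiletane 26 (not isolated)
Conditions: 22 (1.2 equiv), 25 (1.25 equiv), AgOCOCF3 (5 mol %), toluene, −25 → 0 °C; then 9 (1.0 equiv), 0 °C → rt
Reagents that add atoms: none
Why: AgOCOCF3 takes tBu2Si from 25 and passes it to the oxirane oxygen of 22, and the resulting silyl-oxonium ylide undergoes a Stevens-type 1,2-shift of the allylic carbon from O to Si (oxirane to 1,2-oxasiletane, a three-to-four ring expansion by formal C–O insertion) to give the strained, Lewis acidic allylsilane 26. Aldehyde 9 binds to silicon and is attacked by the vinyl CH2 terminus through a six-membered chair (syn-SE2'), so that the C–C and Si–O bonds form while C–Si breaks and the four-membered ring grows by four atoms into the trans-dioxasilacyclooctene 27. The closest known reaction type is the silver-catalysed insertion of di-tert-butylsilylene into vinyl epoxides followed by uncatalysed allylation of aldehydes to trans-1,3-dioxa-2-silacyclooct-5-enes, applied here to a 2,2,3-trisubstituted oxirane. The tertiary stereocentre is carried over because its C–O bond is never broken, the transient C–Si centre should form with retention because silicon stays tethered to the departing oxygen and closes on the same face, and that centre then controls the new one through a chair with the CMe2-thiazolyl group equatorial and the quaternary carbon pseudo-equatorial, which gives the (R)-carbinol and the E alkene together. Regioselectivity for the allylic rather than the tertiary C–O bond rests on allyl stabilisation of the migrating carbon and on the reluctance of tBu2Si to bond to a fully substituted carbon. Chemoselectivity rests on the absence of O–H and N–H bonds in 22, on the reversible binding of silylene to the N-silyl carbamate, which has no exit path, and on adding 9 (with its alkenes and thiazole) only after 25 has been consumed.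

Step 15
Reactants: 27 (4R,5E,8R)-dioxasilacyclooctene from step 14
Product: 28 target, methyl N-[(3R,4E,7R)-3,7-dihydroxy-8-{4-[(2Z)-hexa-2,5-dien-1-yl]-1,3-thiazol-2-yl}-3-(hydroxymethyl)-8-methylnon-4-en-1-yl]carbamate
Conditions: HF·pyridine, pyridine, THF, 0 °C → rt
Reagents that add atoms: none
Why: Fluoride-driven cleavage of all Si–O and Si–N bonds releases the triol and the N–H carbamate in one operation, the pyridine buffer protects the tertiary allylic alcohol from ionisation, and no stereocentre is touched.

**Compound list**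
1 | ethyl 2-cyano-2-methylpropanoate | CCOC(=O)C(C)(C)C#N | starting material
2 | ethyl 3-amino-2,2-dimethyl-3-thioxopropanoate | CCOC(=O)C(C)(C)C(N)=S | intermediate
3 | ethyl 4-chloroacetoacetate | CCOC(=O)CC(=O)CCl | starting material
4 | ethyl 2-[4-(2-ethoxy-2-oxoethyl)-1,3-thiazol-2-yl]-2-methylpropanoate | CCOC(=O)Cc1csc(C(C)(C)C(=O)OCC)n1 | intermediate
5 | ethyl 2-methyl-2-[4-(2-oxoethyl)-1,3-thiazol-2-yl]propanoate | CCOC(=O)C(C)(C)c1nc(CC=O)cs1 | intermediate
6 | but-3-en-1-yltriphenylphosphonium bromide | C=CCC[P+](c1ccccc1)(c1ccccc1)c1ccccc1.[Br-] | starting material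
7 | but-3-en-1-ylidenetriphenylphosphorane | C=CCC=P(c1ccccc1)(c1ccccc1)c1ccccc1 | intermediate
8 | ethyl 2-{4-[(2Z)-hexa-2,5-dien-1-yl]-1,3-thiazol-2-yl}-2-methylpropanoate | C=CC/C=C\Cc1csc(C(C)(C)C(=O)OCC)n1 | intermediate
9 | 2-{4-[(2Z)-hexa-2,5-dien-1-yl]-1,3-thiazol-2-yl}-2-methylpropanal | C=CC/C=C\Cc1csc(C(C)(C)C=O)n1 | intermediate
10 | acryloyl chloride | C=CC(=O)Cl | starting material
11 | acryloyl azide | C=CC(=O)N=[N+]=[N-] | intermediate
12 | vinyl isocyanate | C=CN=C=O | intermediate
13 | methyl N-ethenylcarbamate | C=CNC(=O)OC | intermediate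
14 | 4-bromofuran-2(5H)-one | O=C1C=C(Br)CO1 | starting material
15 | methyl N-[2-(9-borabicyclo[3.3.1]nonan-9-yl)ethyl]carbamate | COC(=O)NCCB1C2CCCC1CCC2 | intermediate
16 | methyl N-[2-(5-oxo-2,5-dihydrofuran-3-yl)ethyl]carbamate | COC(=O)NCCC1=CC(=O)OC1 | intermediate
17 | methyl N-[2-(5-hydroxy-2,5-dihydrofuran-3-yl)ethyl]carbamate (lactol epimers) | COC(=O)NCCC1=CC(O)OC1 | intermediate
18 | methyl N-[(3Z)-3-(hydroxymethyl)-5-oxopent-3-en-1-yl]carbamate | O=C/C=C(\CO)CCNC(=O)OC | intermediate
19 | methyl N-[(3Z)-3-(hydroxymethyl)hexa-3,5-dien-1-yl]carbamate | C=C/C=C(\CO)CCNC(=O)OC | intermediate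
20 | methyl N-{2-[(2S,3R)-3-ethenyl-2-(hydroxymethyl)oxiran-2-yl]ethyl}carbamate | C=C[C@H]1O[C@]1(CO)CCNC(=O)OC | intermediate
21 | O-TBS ether of 20, (2S,3R) | C=C[C@H]1O[C@]1(CO[Si](C)(C)C(C)(C)C)CCNC(=O)OC | intermediate
22 | N,O-bis-TBS derivative of 20, (2S,3R) | C=C[C@H]1O[C@]1(CO[Si](C)(C)C(C)(C)C)CCN([Si](C)(C)C(C)(C)C)C(=O)OC | intermediate
23 | di-tert-butyldichlorosilane | CC(C)(C)[Si](Cl)(Cl)C(C)(C)C | starting material
24 | cyclohexene | C1=CCCCC1 | starting material
25 | cis-7,7-di-tert-butyl-7-silabicyclo[4.1.0]heptane | CC(C)(C)[Si]1(C(C)(C)C)[C@H]2CCCC[C@@H]12 | intermediate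
26 | (3R,4S)-2,2-di-tert-butyl-3-ethenyl-1,2-oxasiletane carrying CH2OTBS (cis to ethenyl) and CH2CH2N(TBS)CO2Me at C4 | C=C[C@H]1[Si](C(C)(C)C)(C(C)(C)C)O[C@]1(CO[Si](C)(C)C(C)(C)C)CCN([Si](C)(C)C(C)(C)C)C(=O)OC | intermediate
27 | (4R,5E,8R)-1,3-dioxa-2-silacyclooct-5-ene of step 14 | C=CC/C=C\Cc1csc(C(C)(C)[C@@H]2O[Si](C(C)(C)C)(C(C)(C)C)O[C@](CO[Si](C)(C)C(C)(C)C)(CCN([Si](C)(C)C(C)(C)C)C(=O)OC)/C=C/C2)n1 | intermediate
28 | methyl N-[(3R,4E,7R)-3,7-dihydroxy-8-{4-[(2Z)-hexa-2,5-dien-1-yl]-1,3-thiazol-2-yl}-3-(hydroxymethyl)-8-methylnon-4-en-1-yl]carbamate | C=CC/C=C\Cc1csc(C(C)(C)[C@H](O)C/C=C/[C@@](O)(CO)CCNC(=O)OC)n1 | target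

**Totals**
Total step count: 15.
Longest linear sequence: 9 steps (6, 7, 8, 9, 10, 11, 12, 14, 15).

**Steps most likely to fail**

Step 14.
- What may go wrong:
  - Stereochemical information may be lost during the ring expansion through bond rotation in an opened allyl/silyl pair.
  - The oxasiletane may undergo Peterson-type cycloreversion to a diene.
  - The silylene may be captured by the carbamate.
  - The hindered aldehyde may react sluggishly.
- Fallback (sets out from 22 and 9, returns at 28): the same two carbons are joined by a reductive Barbier-type coupling.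
  - SmI2 with catalytic Pd(PPh3)4 in THF turns the π-allyl complex formed from zerovalent palladium and the vinyl oxirane into an allylsamarium species, which attacks through its unsubstituted terminus. The N–Si bond is lost on aqueous work-up. This should give the carbinol-epimeric mono-TBS ether of the target F1.
  - Dess–Martin oxidation gives the mono-TBS β,γ-unsaturated ketone F2.
  - Corey–Bakshi–Shibata reduction with the (S)-Me-CBS oxazaborolidine and catecholborane, with the quaternary carbon as the large group, sets the (R)-carbinol in the mono-TBS ether of the target F3.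
  - HF·pyridine as in step 15 then gives 28.

Step 10.
- What may go wrong:
  - Oxygen transfer to a Z-configured allylic alcohol may be slow and poorly face-selective.
  - Titanium may promote opening of the labile vinyl oxirane by isopropoxide, tartrate or the carbamate carbonyl.
- Fallback (sets out from 19, returns at 21): the directing-group approach is given up.
  - TBSCl/imidazole gives the dienol TBS ether F4.
  - A Shi epoxidation follows (D-fructose-derived ketone, KHSO5, K2CO3 buffer, MeCN/dimethoxymethane/H2O, 0 °C). It should oxidise the more electron-rich trisubstituted alkene of the diene from the face set by the spiro transition state and deliver 21 directly.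

Step 4.
- What may go wrong: the ylide may deprotonate the acidic thiazolyl-acetaldehyde, leading to enolate formation, self-condensation or migration of the alkene into conjugation.
- Fallback (sets out from 2, returns at 8): the Z alkene is made from an alkyne instead.
  - Hantzsch reaction of 2 with 1,3-dichloroacetone gives ethyl 2-[4-(chloromethyl)-1,3-thiazol-2-yl]-2-methylpropanoate F5.
  - CuI/NaI/K2CO3 in DMF couples F5 with pent-1-en-4-yne to give ethyl 2-[4-(hex-5-en-2-yn-1-yl)-1,3-thiazol-2-yl]-2-methylpropanoate F6.
  - Semi-hydrogenation (H2, Pd/CaCO3 poisoned with Pb(OAc)2, quinoline) gives 8.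

**Further compounds**
F1 | step 14 | carbinol-epimeric mono-TBS ether of the target | C=CC/C=C\Cc1csc(C(C)(C)C(O)C/C=C/[C@@](O)(CO[Si](C)(C)C(C)(C)C)CCNC(=O)OC)n1
F2 | step 14 | mono-TBS β,γ-unsaturated ketone | C=CC/C=C\Cc1csc(C(C)(C)C(=O)C/C=C/[C@@](O)(CO[Si](C)(C)C(C)(C)C)CCNC(=O)OC)n1
F3 | step 14 | mono-TBS ether of the target | C=CC/C=C\Cc1csc(C(C)(C)[C@H](O)C/C=C/[C@@](O)(CO[Si](C)(C)C(C)(C)C)CCNC(=O)OC)n1
F4 | step 10 | dienol TBS ether | C=C/C=C(\CO[Si](C)(C)C(C)(C)C)CCNC(=O)OC
F5 | step 4 | ethyl 2-[4-(chloromethyl)-1,3-thiazol-2-yl]-2-methylpropanoate | CCOC(=O)C(C)(C)c1nc(CCl)cs1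
F6 | step 4 | ethyl 2-[4-(hex-5-en-2-yn-1-yl)-1,3-thiazol-2-yl]-2-methylpropanoate | C=CCC#CCc1csc(C(C)(C)C(=O)OCC)n1
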